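The plan rests on cutting the C1(sp2)–C11H2 bond of the eleven-membered ring, between the α-carbon of the enoic acid and the methylene next to the C10 isovalerate. Ring atoms are numbered from the carboxyl-bearing C1 through the alkene carbon C2. Because C3 and C11 sit cis on C1=C2, the ring unfolds to an open-chain (Z)-2-bromoenoate that ends in a primary iodide beside the finished C10 ester. One nickel-catalysed reductive alkenyl–alkyl coupling closes the carbocycle with the alkene geometry, both stereocentres, the C5 methylene and all oxygen functions already in place. The C8 gem-dimethyl group helps the chain fold. C10 comes from (S)-epichlorohydrin, C6 from a Corey–Bakshi–Shibata reduction.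

Key step: step 11

Remark on the chemistry: the SMILES is read as (1E,6S,10S)-6-hydroxy-8,8-dimethyl-5-methylidene-10-[(3-methylbutanoyl)oxy]cycloundec-1-ene-1-carboxylic acid. These ring numbers are also used for the matching atoms of open-chain compounds.

Step 1
Reactants: 1 (S)-epichlorohydrin; 2 prenyl chloride (1-chloro-3-methylbut-2-ene)
Product: 4 (2S)-1-chloro-4,4-dimethylhex-5-en-2-ol, via prenylmagnesium chloride 3 (not isolated)
Conditions: 2, Mg turnings, THF, 0 °C; then 1, no copper salt, −20 → 0 °C; cold 1 M HCl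
Reagents that add atoms: magnesium, [Mg] (held only in 3)
Why: Grignard opening of an epoxide: an allylic magnesium reagent should react through its γ-carbon (SE2′) at the unsubstituted oxirane CH2, which builds the quaternary C8 next to a vinyl group and leaves the chiral-pool C–O stereocentre (future C10, S) untouched.

Step 2
Reactants: 4 (2S)-1-chloro-4,4-dimethylhex-5-en-2-ol; 5 isovaleryl chloride (3-methylbutanoyl chloride)
Product: 6 (2S)-1-chloro-4,4-dimethylhex-5-en-2-yl 3-methylbutanoate
Conditions: pyridine, 4-(dimethylamino)pyridine (cat.), CH2Cl2, 0 °C → rt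
Reagents that add atoms: none
Why: Acyl transfer catalysed by 4-(dimethylamino)pyridine esterifies the secondary alcohol without touching its C–O bond, so C10 keeps its configuration and the final isovalerate doubles as protecting group.

Step 3
Reactants: 6 (2S)-1-chloro-4,4-dimethylhex-5-en-2-yl 3-methylbutanoate
Product: 7 (2S)-1-chloro-4,4-dimethyl-6-oxohexan-2-yl 3-methylbutanoate
Conditions: PdCl2(PhCN)2 (12 mol %), CuCl2·2H2O (12 mol %), AgNO2 (6 mol %), O2 (1 atm), t-BuOH/MeNO2 15:1, rt
Reagents that add atoms: dioxygen, O=O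
Why: Nitrite-modified Wacker-type oxidation: with a quaternary allylic carbon the oxygen should be delivered to the terminal carbon, so the hindered vinyl group gives the aldehyde (C6) rather than the methyl ketone, and ester and alkyl chloride are inert.

Step 4
Reactants: 8 (1,3-dioxolan-2-ylmethyl)magnesium bromide (commercial THF solution); 9 2,3-dibromopropene
Product: 10 2-(3-bromobut-3-en-1-yl)-1,3-dioxolane
Conditions: CuI (10 mol %), THF, 0 °C → rt
Reagents that add atoms: none
Why: Copper-catalysed allylic substitution of the allylic bromide by the Grignard reagent; SN2 and SN2′ attack give the same product and the alkenyl bromide stays intact.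

Step 5
Reactants: 7 (2S)-1-chloro-4,4-dimethyl-6-oxohexan-2-yl 3-methylbutanoate; 10 2-(3-bromobut-3-en-1-yl)-1,3-dioxolane
Product: 12 (2S,6RS)-1-chloro-9-(1,3-dioxolan-2-yl)-6-hydroxy-4,4-dimethyl-7-methylidenenonan-2-yl 3-methylbutanoate, via alkenylchromium dichloride 11 (not isolated)
Conditions: CrCl2 (4 equiv), NiCl2 (5 mol %), DMF, rt; H2O
Reagents that add atoms: chromium dichloride, Cl[Cr]Cl (held only in 11)
Why: Nozaki–Hiyama–Kishi reaction: the alkenylchromium species adds only to the aldehyde and tolerates ester, alkyl chloride and acetal; C6 forms as an epimer mixture that the next two steps correct.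

Step 6
Reactants: 12 (2S,6RS)-allylic alcohol
Product: 13 (2S)-1-chloro-9-(1,3-dioxolan-2-yl)-4,4-dimethyl-7-methylidene-6-oxononan-2-yl 3-methylbutanoate
Conditions: Dess–Martin periodinane, CH2Cl2, 0 °C → rt
Reagents that add atoms: none
Why: Dess–Martin oxidation removes the unselective C6 centre under near-neutral conditions that spare acetal, ester and the 1,1-disubstituted alkene.

Step 7
Reactants: 13 α-methylene ketone
Product: 14 (2S,6S)-1-chloro-9-(1,3-dioxolan-2-yl)-6-hydroxy-4,4-dimethyl-7-methylidenenonan-2-yl 3-methylbutanoate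
Conditions: (R)-2-methyl-CBS-oxazaborolidine [(R)-tetrahydro-1-methyl-3,3-diphenyl-1H,3H-pyrrolo[1,2-c][1,3,2]oxazaborole] (20 mol %), catecholborane, toluene, −78 °C; H2O
Reagents that add atoms: none
Why: Corey–Bakshi–Shibata reduction: with the α-branched alkenyl group as the large and the CH2 flank as the small substituent, the (R)-catalyst should deliver hydride to the face that gives the (6S)-alcohol, and catecholborane at low temperature avoids hydroboration and 1,4-reduction.

Step 8
Reactants: 14 (2S,6S)-allylic alcohol acetal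
Product: 16 (2S,6S)-1-chloro-4,4-dimethyl-7-methylidene-10-oxo-6-[(triethylsilyl)oxy]decan-2-yl 3-methylbutanoate, via lutidinium acetal salt 15 (not isolated)
Conditions: Et3SiOTf (3 equiv), 2,6-lutidine (4.5 equiv), CH2Cl2, 0 °C; then H2O, rt
Reagents that add atoms: triethylsilyl trifluoromethanesulfonate, CC[Si](CC)(CC)OS(=O)(=O)C(F)(F)F; water, O; 2,6-lutidine, Cc1cccc(C)n1 (held only in 15)
Why: Silyl triflate/lutidine chemistry does two known jobs at once: O-silylation of the C6 alcohol, and conversion of the aldehyde acetal into a lutidinium salt that water hydrolyses to the aldehyde under weakly basic conditions that spare the new silyl ether.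

Step 9
Reactants: 16 aldehyde; 17 tert-butyl (triphenylphosphoranylidene)acetate
Product: 19 tert-butyl (2Z,7S,11S)-2-bromo-12-chloro-9,9-dimethyl-6-methylidene-11-[(3-methylbutanoyl)oxy]-7-[(triethylsilyl)oxy]dodec-2-enoate, via bromo ylide 18 (not isolated)
Conditions: 17, N-bromosuccinimide, CH2Cl2, −20 °C; then 16, rt → 40 °C
Reagents that add atoms: N-bromosuccinimide, O=C1CCC(=O)N1Br
Why: Wittig reaction of a stabilised ylide that is brominated before the substrate is added; the ester group ends up trans to the chain as usual, which should give the (Z)-2-bromoenoate with C3 cis to bromine.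

Step 10
Reactants: 19 chloro bromoenoate
Product: 20 tert-butyl (2Z,7S,11S)-2-bromo-12-iodo-9,9-dimethyl-6-methylidene-11-[(3-methylbutanoyl)oxy]-7-[(triethylsilyl)oxy]dodec-2-enoate
Conditions: NaI (10 equiv), acetone, reflux
Reagents that add atoms: sodium iodide, [Na+].[I-]
Why: Finkelstein reaction: SN2 exchange at the primary carbon driven by precipitation of NaCl; the alkenyl bromide cannot react and C10 is not involved.

Step 11
Reactants: 20 iodo bromoenoate
Product: 21 tert-butyl (1E,6S,10S)-8,8-dimethyl-5-methylidene-10-[(3-methylbutanoyl)oxy]-6-[(triethylsilyl)oxy]cycloundec-1-ene-1-carboxylate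
Conditions: NiBr2·dme (dme = 1,2-dimethoxyethane, 30 mol %), 4,4′-di-tert-butyl-2,2′-bipyridine (36 mol %), Mn powder (5 equiv), NaI (1 equiv), N,N-dimethylacetamide, 40 °C, 20 added by syringe pump over 16 h (final 2 mM)
Reagents that add atoms: none
Why: Proposed new method: zerovalent nickel (from NiBr2·dme, the bipyridine and Mn) should insert into the C1(sp2)–Br bond with retention while a monovalent nickel species abstracts iodine from C11 to give a primary radical; capture of that radical by the tethered divalent alkenylnickel centre gives a trivalent nickel species that forms the C1–C11 bond by reductive elimination, and Mn restores the catalyst. The closest known reaction type is the intermolecular nickel-catalysed reductive cross-electrophile coupling of alkenyl bromides with primary alkyl iodides, which tolerates esters and silyl ethers; what is new is its use to close a medium ring. The single ring formed, the eleven-membered carbocycle, closes end to end (both reacting carbons become ring members) through a twelve-membered nickelacycle, whose long C–Ni bonds ease the transannular strain of the closure. No stereocentre is created: C6 and C10 are spectators, and retention at the alkenyl–nickel bond turns the (Z)-bromide into the ring-cis (1E)-enoate. The step needs cross- over homo-coupling, secured by the two different activation modes of C(sp2)–Br and C(sp3)–I, and ring closure over oligomerisation, secured by slow addition at high dilution, the C8 gem-dimethyl (Thorpe–Ingold) fold and the sp2 sites C1, C2 and C5 that remove transannular hydrogens. Loss of the β-isovalerate is held back because Mn does not insert into the C–I bond and radical capture with reductive elimination should be faster than 1,2-acyloxy shift or β-elimination.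

Step 12
Reactants: 21 protected macrocycle
Product: 23 (1E,6S,10S)-6-hydroxy-8,8-dimethyl-5-methylidene-10-[(3-methylbutanoyl)oxy]cycloundec-1-ene-1-carboxylic acid, via trimethylsilyl ester 22 (not isolated)
Conditions: Me3SiOTf (3 equiv), 2,6-lutidine (4 equiv), CH2Cl2, 0 °C → rt; then AcOH/THF/H2O 3:1:1, rt
Reagents that add atoms: trimethylsilyl trifluoromethanesulfonate, C[Si](C)(C)OS(=O)(=O)C(F)(F)F (held only in 22)
Why: Silyl-triflate-induced cleavage of the tert-butyl ester (loss of isobutene) followed by mild acid hydrolysis of the silyl ester and the triethylsilyl ether avoids strong protic acid, base and fluoride, so the allylic alcohol, the methylene group and the isovalerate should survive.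

Compound list
1 | (S)-epichlorohydrin, (2S)-2-(chloromethyl)oxirane | ClC[C@@H]1CO1 | starting material
2 | prenyl chloride, 1-chloro-3-methylbut-2-ene | CC(C)=CCCl | starting material
3 | prenylmagnesium chloride | CC(C)=CC[Mg]Cl | intermediate
4 | (2S)-1-chloro-4,4-dimethylhex-5-en-2-ol | ClC[C@@H](O)CC(C)(C)C=C | intermediate
5 | isovaleryl chloride, 3-methylbutanoyl chloride | CC(C)CC(=O)Cl | starting material
6 | (2S)-1-chloro-4,4-dimethylhex-5-en-2-yl 3-methylbutanoate | ClC[C@@H](OC(=O)CC(C)C)CC(C)(C)C=C | intermediate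
7 | (2S)-1-chloro-4,4-dimethyl-6-oxohexan-2-yl 3-methylbutanoate | ClC[C@@H](OC(=O)CC(C)C)CC(C)(C)CC=O | intermediate
8 | (1,3-dioxolan-2-ylmethyl)magnesium bromide | Br[Mg]CC1OCCO1 | starting material
9 | 2,3-dibromopropene | C=C(Br)CBr | starting material
10 | 2-(3-bromobut-3-en-1-yl)-1,3-dioxolane | C=C(Br)CCC1OCCO1 | intermediate
11 | [4-(1,3-dioxolan-2-yl)but-1-en-2-yl]chromium dichloride | C=C([Cr](Cl)Cl)CCC1OCCO1 | intermediate
12 | (2S,6RS)-1-chloro-9-(1,3-dioxolan-2-yl)-6-hydroxy-4,4-dimethyl-7-methylidenenonan-2-yl 3-methylbutanoate | ClC[C@@H](OC(=O)CC(C)C)CC(C)(C)CC(O)C(=C)CCC1OCCO1 | intermediate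
13 | (2S)-1-chloro-9-(1,3-dioxolan-2-yl)-4,4-dimethyl-7-methylidene-6-oxononan-2-yl 3-methylbutanoate | ClC[C@@H](OC(=O)CC(C)C)CC(C)(C)CC(=O)C(=C)CCC1OCCO1 | intermediate
14 | (2S,6S)-1-chloro-9-(1,3-dioxolan-2-yl)-6-hydroxy-4,4-dimethyl-7-methylidenenonan-2-yl 3-methylbutanoate | ClC[C@@H](OC(=O)CC(C)C)CC(C)(C)C[C@H](O)C(=C)CCC1OCCO1 | intermediate
15 | lutidinium acetal salt: C6–OSiEt3, former acetal carbon bearing N-(2,6-lutidinium) and OCH2CH2OSiEt3 (epimers at that carbon), triflate counter-ion | ClC[C@@H](OC(=O)CC(C)C)CC(C)(C)C[C@H](O[Si](CC)(CC)CC)C(=C)CCC(OCCO[Si](CC)(CC)CC)[n+]1c(C)cccc1C.[O-]S(=O)(=O)C(F)(F)F | intermediate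
16 | (2S,6S)-1-chloro-4,4-dimethyl-7-methylidene-10-oxo-6-[(triethylsilyl)oxy]decan-2-yl 3-methylbutanoate | ClC[C@@H](OC(=O)CC(C)C)CC(C)(C)C[C@H](O[Si](CC)(CC)CC)C(=C)CCC=O | intermediate
17 | tert-butyl (triphenylphosphoranylidene)acetate | CC(C)(C)OC(=O)C=P(c1ccccc1)(c1ccccc1)c1ccccc1 | starting material
18 | tert-butyl bromo(triphenylphosphoranylidene)acetate | CC(C)(C)OC(=O)C(Br)=P(c1ccccc1)(c1ccccc1)c1ccccc1 | intermediate
19 | tert-butyl (2Z,7S,11S)-2-bromo-12-chloro-9,9-dimethyl-6-methylidene-11-[(3-methylbutanoyl)oxy]-7-[(triethylsilyl)oxy]dodec-2-enoate | ClC[C@@H](OC(=O)CC(C)C)CC(C)(C)C[C@H](O[Si](CC)(CC)CC)C(=C)CC/C=C(Br)/C(=O)OC(C)(C)C | intermediate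
20 | tert-butyl (2Z,7S,11S)-2-bromo-12-iodo-9,9-dimethyl-6-methylidene-11-[(3-methylbutanoyl)oxy]-7-[(triethylsilyl)oxy]dodec-2-enoate | IC[C@@H](OC(=O)CC(C)C)CC(C)(C)C[C@H](O[Si](CC)(CC)CC)C(=C)CC/C=C(Br)/C(=O)OC(C)(C)C | intermediate
21 | tert-butyl (1E,6S,10S)-8,8-dimethyl-5-methylidene-10-[(3-methylbutanoyl)oxy]-6-[(triethylsilyl)oxy]cycloundec-1-ene-1-carboxylate | C=C1CC/C=C(/C(=O)OC(C)(C)C)C[C@@H](OC(=O)CC(C)C)CC(C)(C)C[C@@H]1O[Si](CC)(CC)CC | intermediate
22 | trimethylsilyl (1E,6S,10S)-8,8-dimethyl-5-methylidene-10-[(3-methylbutanoyl)oxy]-6-[(triethylsilyl)oxy]cycloundec-1-ene-1-carboxylate | C=C1CC/C=C(/C(=O)O[Si](C)(C)C)C[C@@H](OC(=O)CC(C)C)CC(C)(C)C[C@@H]1O[Si](CC)(CC)CC | intermediate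
23 | (1E,6S,10S)-6-hydroxy-8,8-dimethyl-5-methylidene-10-[(3-methylbutanoyl)oxy]cycloundec-1-ene-1-carboxylic acid | C=C1CC/C=C(/C(=O)O)C[C@@H](OC(=O)CC(C)C)CC(C)(C)C[C@@H]1O | target

Total step count: 12. Longest linear sequence: 11 steps (steps 1–3 and 5–12).

Steps most likely to fail

Step 11. Intermolecular radical capture may lead to oligomers. Either terminus may be hydrodehalogenated. The β-acyloxy group may be lost reductively to leave a terminal alkene before the ring closes. The fallback uses known chemistry and closes the same C1–C11 bond with a soft enolate. It sets out from 16 and comes back to the route at 21. Roskamp homologation of 16 with tert-butyl diazoacetate and SnCl2 (cat.) in CH2Cl2 gives the open-chain β-keto ester F1. NaI in refluxing acetone gives the iodo β-keto ester F2. Cs2CO3 in MeCN at high dilution closes the ring by C-alkylation to the cyclic β-keto ester F3. NaBH4 in MeOH at 0 °C gives the cyclic β-hydroxy ester F4, and MsCl/Et3N gives the cyclic β-mesyloxy ester F5. DBU then triggers an E1cB elimination that can place the alkene only between C1 and C2 and should give 21.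

Step 1. The allylic Grignard reagent may attack through its α-carbon to give the linear prenyl product, or magnesium halide may open the epoxide. The fallback gives up the chiral pool and buys the quaternary carbon. It does not set out from 1 or 2 but from commercial methyl 3,3-dimethylpent-4-enoate F6, and it comes back to the route at 4. DIBAL-H in CH2Cl2 at −78 °C gives 3,3-dimethylpent-4-enal F7. Corey–Chaykovsky methylenation (Me3SI, NaH, DMSO) gives racemic 2-(2,2-dimethylbut-3-en-1-yl)oxirane F8. Jacobsen hydrolytic kinetic resolution, with the enantiomer of [N,N′-bis(3,5-di-tert-butylsalicylidene)-1,2-cyclohexanediaminato]cobalt acetate that hydrolyses the (R)-epoxide, leaves (2S)-2-(2,2-dimethylbut-3-en-1-yl)oxirane F9. LiCl/AcOH in THF opens F9 at the terminal carbon to 4.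

Step 7. Facial selectivity may be poor, because the neopentyl-type CH2 flank is nearly as bulky as the alkenyl flank. The fallback sets C6 in the C–C bond-forming event instead of in a reduction. It sets out from 7 and 10 and comes back to the route at 14, so 12 and 13 are bypassed. A catalytic asymmetric Nozaki–Hiyama–Kishi coupling is used: CrCl2 with a chiral 2-(2-sulfonamidophenyl)oxazoline ligand, NiCl2(2,9-dimethyl-1,10-phenanthroline), Mn, Cp2ZrCl2, LiCl, MeCN. It puts the new carbinol under ligand control, with the ligand enantiomer chosen for the (6S) product. It makes no new compound (F0).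

Further compounds
F1 | step 11 | tert-butyl (7S,11S)-12-chloro-9,9-dimethyl-6-methylidene-11-[(3-methylbutanoyl)oxy]-3-oxo-7-[(triethylsilyl)oxy]dodecanoate | ClC[C@@H](OC(=O)CC(C)C)CC(C)(C)C[C@H](O[Si](CC)(CC)CC)C(=C)CCC(=O)CC(=O)OC(C)(C)C
F2 | step 11 | tert-butyl (7S,11S)-12-iodo-9,9-dimethyl-6-methylidene-11-[(3-methylbutanoyl)oxy]-3-oxo-7-[(triethylsilyl)oxy]dodecanoate | IC[C@@H](OC(=O)CC(C)C)CC(C)(C)C[C@H](O[Si](CC)(CC)CC)C(=C)CCC(=O)CC(=O)OC(C)(C)C
F3 | step 11 | tert-butyl 8,8-dimethyl-5-methylidene-10-[(3-methylbutanoyl)oxy]-2-oxo-6-[(triethylsilyl)oxy]cycloundecane-1-carboxylate, C6 and C10 arranged as in 21, epimers at C1 | C=C1CCC(=O)C(C(=O)OC(C)(C)C)C[C@@H](OC(=O)CC(C)C)CC(C)(C)C[C@@H]1O[Si](CC)(CC)CC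
F4 | step 11 | tert-butyl 2-hydroxy-8,8-dimethyl-5-methylidene-10-[(3-methylbutanoyl)oxy]-6-[(triethylsilyl)oxy]cycloundecane-1-carboxylate, C6 and C10 arranged as in 21, epimers at C1 and C2 | C=C1CCC(O)C(C(=O)OC(C)(C)C)C[C@@H](OC(=O)CC(C)C)CC(C)(C)C[C@@H]1O[Si](CC)(CC)CC
F5 | step 11 | tert-butyl 2-[(methylsulfonyl)oxy]-8,8-dimethyl-5-methylidene-10-[(3-methylbutanoyl)oxy]-6-[(triethylsilyl)oxy]cycloundecane-1-carboxylate, C6 and C10 arranged as in 21, epimers at C1 and C2 | C=C1CCC(OS(C)(=O)=O)C(C(=O)OC(C)(C)C)C[C@@H](OC(=O)CC(C)C)CC(C)(C)C[C@@H]1O[Si](CC)(CC)CC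
F6 | step 1 | methyl 3,3-dimethylpent-4-enoate | C=CC(C)(C)CC(=O)OC
F7 | step 1 | 3,3-dimethylpent-4-enal | C=CC(C)(C)CC=O
F8 | step 1 | racemic 2-(2,2-dimethylbut-3-en-1-yl)oxirane | C=CC(C)(C)CC1CO1
F9 | step 1 | (2S)-2-(2,2-dimethylbut-3-en-1-yl)oxirane | C1O[C@H]1CC(C)(C)C=C
F0 | step 7 | none | none
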